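The route rests on cutting C7–C11, so that the γ-lactone (O6, C6, C7, C11, C12) is annulated last onto the finished oxygen-bridged ten-membered carbocycle. The feature exploited is that the lactone junction C7 is flanked by oxygen-bearing C6 on one side and by the vicinal diol carbons C8 and C9 on the other. A C7=C8 double bond with allylic hydrogens on C9 is therefore an ene partner for a ketone carried by O6. One intramolecular carbonyl-ene reaction forms C7–C11, closes the lactone, sets C7 and C11, and shifts the alkene to C8=C9, ready for cis-dihydroxylation. The substrate is the pyruvate ester of the bicyclic 3(2H)-furanone bis-allylic alcohol (4Z,7Z), built by ynone cyclisation and ring-closing metathesis.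

Key step: step 13

Remark on numbering: germacrane numbering is used throughout (C1 furanone ketone, C2=C3, ether bridge C3–O–C10, C4(C15)=C5, C6–O6 lactone oxygen, C7, C8, C9, C10(C14), C11, C12 lactone carbonyl, C13).

Remark on the geometry of the migrated alkene: C8=C9 lies in the nine-membered ring O–C3–C4–C5–C6–C7–C8–C9–C10, whose torsions about C4=C5, C3–O and O–C10 are locked by the Z alkene and the flat furanone; a trans double bond next to C10 would point C7 away from C6 and cannot be bridged, so the ene product is drawn Z, and only a Z alkene maps onto (8S,9S) by syn-dihydroxylation.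

Remark on the promoter: closing the five-membered ring needs the C11=O bond turned roughly perpendicular to the ester plane, which a two-point (chelating) Lewis acid would oppose, and the basic C1 carbonyl would tie up a catalyst; an excess of the one-point, proton-scavenging Me2AlCl is therefore chosen.

**Route**

Step 1
Reactants: 1 (R)-lactic acid; 2 pivalaldehyde
Product: 3 (2R,5R)-2-tert-butyl-5-methyl-1,3-dioxolan-4-one (cis isomer)
Conditions: p-TsOH (cat.), pentane, reflux, Dean–Stark; recrystallisation from pentane, −78 °C
Reagents that add atoms: pivalaldehyde 2, CC(C)(C)C=O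
Why: Acid-catalysed acetalisation (first half of the self-regeneration-of-stereocentres tactic) leaves the lactic acid centre untouched and, being reversible, should favour the cis acetal, whose new centre C2 is secured by crystallisation.

Step 2
Reactants: 3 (2R,5R)-2-tert-butyl-5-methyl-1,3-dioxolan-4-one; 4 allyl bromide
Product: 6 (2R,5S)-5-allyl-2-tert-butyl-5-methyl-1,3-dioxolan-4-one, via lithium enolate 5 (not isolated)
Conditions: LDA, THF, −78 °C; then 4, −78 to −30 °C
Reagents that add atoms: allyl bromide 4, C=CCBr
Why: Enolate alkylation takes place anti to the tert-butyl group, so allyl takes the place of the former hydrogen and the future C10 is set as S.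

Step 3
Reactants: 6 (2R,5S)-5-allyl-2-tert-butyl-5-methyl-1,3-dioxolan-4-one
Product: 7 (S)-2-hydroxy-N-methoxy-N,2-dimethylpent-4-enamide
Conditions: MeNH(OMe)·HCl, i-PrMgCl, THF, −20 to 0 °C; H2O work-up
Reagents that add atoms: N,O-dimethylhydroxylamine hydrochloride, CNOC.Cl
Why: Weinreb aminolysis, in which the magnesium amide opens the activated acetal ester and the hemiacetal alkoxide sheds pivalaldehyde, does not involve the quaternary centre.

Step 4
Reactants: 8 (Z)-3-methylpent-2-en-4-yn-1-ol
Product: 9 (Z)-3-methylpent-2-en-4-ynal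
Conditions: activated MnO2, CH2Cl2, rt
Reagents that add atoms: none
Why: Heterogeneous, neutral allylic oxidation with MnO2 stops at the aldehyde and should keep the Z geometry that later becomes C4=C5.

Step 5
Reactants: 9 (Z)-3-methylpent-2-en-4-ynal; 10 vinylmagnesium bromide
Product: 11 rac-(Z)-5-methylhepta-1,4-dien-6-yn-3-ol
Conditions: THF, −78 °C; H2O work-up
Reagents that add atoms: vinylmagnesium bromide 10, C=C[Mg]Br
Why: Grignard 1,2-addition to the enal is much faster at −78 °C than deprotonation of the terminal alkyne; the new carbinol (future C6) is racemic at this stage.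

Step 6
Reactants: 11 rac-(Z)-5-methylhepta-1,4-dien-6-yn-3-ol
Product: 12 (3S,4Z)-5-methylhepta-1,4-dien-6-yn-3-ol
Conditions: Novozym 435 (immobilised Candida antarctica lipase B), vinyl acetate, MTBE, 30 °C, run slightly past half conversion; chromatography
Reagents that add atoms: none
Why: Lipase kinetic resolution under the Kazlauskas rule (vinyl as the medium group, branched Z-enynyl as the large group) should acetylate the R alcohol and leave the required S alcohol, which fixes C6.

Step 7
Reactants: 12 (3S,4Z)-5-methylhepta-1,4-dien-6-yn-3-ol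
Product: 13 (3S,4Z)-3-(tert-butyldimethylsilyloxy)-5-methylhepta-1,4-dien-6-yne
Conditions: TBSCl, imidazole, DMF, rt
Reagents that add atoms: tert-butyldimethylsilyl chloride, CC(C)(C)[Si](C)(C)Cl
Why: Standard silylation masks O6, which would otherwise consume base and cyclise onto the alkyne to a furan in steps 8 and 9.

Step 8
Reactants: 7 (S)-2-hydroxy-N-methoxy-N,2-dimethylpent-4-enamide; 13 (3S,4Z)-3-(tert-butyldimethylsilyloxy)-5-methylhepta-1,4-dien-6-yne
Product: 16 (4S,8Z,10S)-10-(tert-butyldimethylsilyloxy)-4-hydroxy-4,8-dimethyldodeca-1,8,11-trien-6-yn-5-one, via chloromagnesium alkoxide 14 (not isolated), via lithium acetylide 15 (not isolated)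
Conditions: 7, i-PrMgCl (1.05 equiv), THF, −40 °C; 13, n-BuLi, THF, −78 °C; combine, −78 to 0 °C; H2O work-up
Reagents that add atoms: none
Why: Weinreb ketone synthesis, where the chelated tetrahedral adduct prevents over-addition and pre-forming the magnesium alkoxide spares the resolved alkyne, joins C1 to C2 without touching either stereocentre.

Step 9
Reactants: 16 hydroxy ynone
Product: 17 (2S)-2-allyl-2-methyl-5-[(2Z,4S)-4-(tert-butyldimethylsilyloxy)hexa-2,5-dien-2-yl]furan-3(2H)-one
Conditions: [(4-CF3C6H4)3P]AuCl (5 mol%), AgOTf (5 mol%), toluene, rt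
Reagents that add atoms: none
Why: Gold-catalysed 5-endo-dig oxa-cyclisation of a γ-hydroxy ynone puts the free tertiary hydroxyl on the electrophilic β-carbon C3 and forms the 3(2H)-furanone under neutral conditions that spare the silyl ether and both stereocentres.

Step 10
Reactants: 17 furanone triene
Product: 18 bicyclic furanone 6-O-TBS ether (4Z,7Z,6S,10S)
Conditions: second-generation Hoveyda–Grubbs catalyst (H2IMes)Cl2Ru=CH(2-i-PrOC6H4) (10 mol%, in portions), 1,4-benzoquinone (20 mol%), toluene (1 mM), 80 °C, argon sparge
Reagents that add atoms: none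
Why: Ring-closing metathesis starts at the unhindered allyl terminus and closes on the vinyl group with loss of ethene; the Z C4=C5 turn brings the termini together and the nine-membered oxacycle formed should hold only a cis C7=C8 bond.

Step 11
Reactants: 18 bicyclic furanone 6-O-TBS ether
Product: 19 bicyclic bis-allylic alcohol (4Z,7Z,6S,10S)
Conditions: HF·pyridine, pyridine, THF, 0 °C to rt
Reagents that add atoms: none
Why: Buffered fluoride desilylation avoids base at the vinylogously acidic C6–H, and the electron-poor dienone keeps the bis-allylic carbinol from ionising.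

Step 12
Reactants: 19 bicyclic bis-allylic alcohol; 20 pyruvic acid
Product: 21 bicyclic furanone bis-allylic pyruvate (4Z,7Z,6S,10S)
Conditions: DCC, DMAP (10 mol%), CH2Cl2, −20 to 0 °C
Reagents that add atoms: pyruvic acid 20, CC(=O)C(=O)O
Why: Steglich esterification acylates O6 with retention at C6 under near-neutral, cold conditions suited to a labile allylic α-keto ester.

Step 13
Reactants: 21 bicyclic furanone bis-allylic pyruvate
Product: 23 α-hydroxy-α-methyl trans-fused γ-lactone bearing the Z C8=C9 alkene (6R,7R,10S,11R), via aluminium alkoxide 22 (not isolated)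
Conditions: Me2AlCl (3 equiv), CH2Cl2, −78 to −20 °C; aq. Rochelle salt
Reagents that add atoms: none
Why: Proposed new method: Me2AlCl on the ketone oxygen of the pyruvate lowers its LUMO, C11 bonds to C7 on the convex face while the C9 hydrogen standing perpendicular to the π plane on that same face passes to the carbonyl oxygen through a six-centre transition state, and loss of methane from the aluminium-bound alcohol makes the step irreversible. The closest known reaction types are alkylaluminium halide-promoted carbonyl-ene cyclisations and Lewis acid-promoted ene reactions of pyruvate and glyoxylate esters, whereas a bis-allylic ester tether closing a γ-lactone on a medium ring is without precedent. The lactone closes in a 5-exo-trig mode at the proximal alkene carbon (C8 and the carbonyl oxygen both stay outside the ring), which requires the s-cis ester rotamer and a twisted dicarbonyl and hence a one-point Lewis acid. C7 is set by allylic 1,3-strain, since H6 lies in the plane of the Z alkene and O6 with its ketone can then reach only the face that gives the trans-fused lactone (H6 and H7 anti), and C11 is set by the cyclic hydrogen transfer, which forces the oxygen to lie over C8–C9 so that the hydroxyl ends cis to C8 and anti to H7. The ring holds the C7=C8–C9–C10 torsion small, so the migrated alkene should form Z. The site selectivity needed (C7=C8 rather than C4=C5) comes from conjugation of C4=C5 with the furanone, reinforced by aluminium parked on the C1 carbonyl, which also disfavours ionisation of the C6–O6 bond.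

Step 14
Reactants: 23 ene lactone
Product: 24 8,9,11-triol (6R,7R,8S,9S,10S,11R)
Conditions: OsO4 (10 mol%), NMO, acetone–H2O, rt
Reagents that add atoms: osmium tetroxide, O=[Os](=O)(=O)=O; N-methylmorpholine N-oxide, C[N+]1([O-])CCOCC1; water, O
Why: Upjohn syn-dihydroxylation attacks the only alkene not deactivated by conjugation, and because its inner face lies over the furanone ring osmium should add from the convex β face (where the C11 hydroxyl can assist by hydrogen bonding), setting 8S and 9S together.

Step 15
Reactants: 24 8,9,11-triol; 25 tigloyl chloride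
Product: 26 8-O-tiglate 9,11-diol
Conditions: pyridine, DMAP (cat.), CH2Cl2, −20 °C
Reagents that add atoms: tigloyl chloride 25, C/C=C(\C)C(=O)Cl
Why: Kinetically controlled acylation should pick O8, because the C9 hydroxyl is neopentyl (next to quaternary C10) and hydrogen-bonded to C1=O while the C11 hydroxyl is tertiary; no stereocentre changes.

Step 16
Reactants: 26 8-O-tiglate 9,11-diol
Product: 27 8-O-tiglate 9-O-triethylsilyl ether with free C11 hydroxyl
Conditions: TESOTf (1.1 equiv), 2,6-lutidine, CH2Cl2, −78 °C
Reagents that add atoms: triethylsilyl triflate, CC[Si](CC)(CC)OS(=O)(=O)C(F)(F)F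
Why: Low-temperature silylation takes the secondary O9 ahead of the tertiary, electron-poor C11 hydroxyl; this stops acyl migration, keeps O9 away from the dehydrating agent and blocks retro-aldol cleavage of C9–C10 in step 18.

Step 17
Reactants: 27 9-O-TES 8-O-tiglate hydroxy lactone
Product: 28 α-methylene γ-lactone (8-O-tiglate, 9-O-TES)
Conditions: Burgess reagent MeO2CN(−)SO2N(+)Et3 (3 equiv), toluene, 60 °C
Reagents that add atoms: none
Why: Burgess dehydration is a syn elimination, and since H7 is anti to the C11 oxygen only a C13 hydrogen can be reached, so the exocyclic methylene should form instead of the endocyclic butenolide.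

Step 18
Reactants: 28 α-methylene γ-lactone
Product: 29 11,13-spiro-epoxy lactone with the epoxide oxygen α (11R)
Conditions: t-BuOOH (anhydrous, decane), n-BuLi, THF, −78 to −30 °C; H2O work-up
Reagents that add atoms: tert-butyl hydroperoxide, CC(C)(C)OO
Why: Weitz–Scheffer epoxidation adds the peroxide anion to C13 of the only unhindered Michael acceptor (the tiglate is α,β-disubstituted and C5 is buried in the ring), and the enolate closes on oxygen from the exposed α face, syn to H7 and away from C8 and its acyloxy group, which sets C11.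

Step 19
Reactants: 29 11,13-spiro-epoxy lactone
Product: 31 target CNP0272644.2 (6R,7S,8S,9S,10S,11S), via silylated chlorohydrin 30 (not isolated)
Conditions: conc. aq. HCl (5 equiv), THF, 0 °C to rt
Reagents that add atoms: hydrogen chloride, Cl
Why: Acid-promoted SN2 opening by chloride occurs at primary C13 (C11 is tertiary and next to the carbonyl, so it does not ionise) and keeps the C11–O bond, and the same acid hydrolyses the triethylsilyl ether at O9.

**Compound list**

1 | (R)-lactic acid | C[C@@H](O)C(=O)O | starting material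
2 | pivalaldehyde | CC(C)(C)C=O | starting material
3 | (2R,5R)-2-tert-butyl-5-methyl-1,3-dioxolan-4-one | C[C@H]1O[C@@H](C(C)(C)C)OC1=O | intermediate
4 | allyl bromide | C=CCBr | starting material
5 | lithium enolate of 3 | CC1=C([O-])O[C@H](C(C)(C)C)O1.[Li+] | intermediate
6 | (2R,5S)-5-allyl-2-tert-butyl-5-methyl-1,3-dioxolan-4-one | C[C@@]1(CC=C)O[C@@H](C(C)(C)C)OC1=O | intermediate
7 | (S)-2-hydroxy-N-methoxy-N,2-dimethylpent-4-enamide | C=CC[C@](C)(O)C(=O)N(C)OC | intermediate
8 | (Z)-3-methylpent-2-en-4-yn-1-ol | C#C/C(C)=C\CO | starting material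
9 | (Z)-3-methylpent-2-en-4-ynal | C#C/C(C)=C\C=O | intermediate
10 | vinylmagnesium bromide | C=C[Mg]Br | starting material
11 | rac-(Z)-5-methylhepta-1,4-dien-6-yn-3-ol | C#C/C(C)=C\C(O)C=C | intermediate
12 | (3S,4Z)-5-methylhepta-1,4-dien-6-yn-3-ol | C#C/C(C)=C\[C@@H](O)C=C | intermediate
13 | (3S,4Z)-3-(tert-butyldimethylsilyloxy)-5-methylhepta-1,4-dien-6-yne | C#C/C(C)=C\[C@@H](O[Si](C)(C)C(C)(C)C)C=C | intermediate
14 | chloromagnesium alkoxide of 7 | C=CC[C@](C)(O[Mg]Cl)C(=O)N(C)OC | intermediate
15 | lithium acetylide of 13 | [Li]C#C/C(C)=C\[C@@H](O[Si](C)(C)C(C)(C)C)C=C | intermediate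
16 | (4S,8Z,10S)-10-(tert-butyldimethylsilyloxy)-4-hydroxy-4,8-dimethyldodeca-1,8,11-trien-6-yn-5-one | C=CC[C@](C)(O)C(=O)C#C/C(C)=C\[C@@H](O[Si](C)(C)C(C)(C)C)C=C | intermediate
17 | (2S)-2-allyl-2-methyl-5-[(2Z,4S)-4-(tert-butyldimethylsilyloxy)hexa-2,5-dien-2-yl]furan-3(2H)-one | C=CC[C@]1(C)OC(=CC1=O)/C(C)=C\[C@@H](O[Si](C)(C)C(C)(C)C)C=C | intermediate
18 | bicyclic furanone 6-O-TBS ether (4Z,7Z,6S,10S) | CC(C)(C)[Si](C)(C)O[C@H]1/C=C\C[C@]2(C)OC(=CC2=O)/C(C)=C\1 | intermediate
19 | bicyclic furanone bis-allylic alcohol (4Z,7Z,6S,10S) | O[C@H]1/C=C\C[C@]2(C)OC(=CC2=O)/C(C)=C\1 | intermediate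
20 | pyruvic acid | CC(=O)C(=O)O | starting material
21 | bicyclic furanone bis-allylic pyruvate (key-step precursor) | CC(=O)C(=O)O[C@H]1/C=C\C[C@]2(C)OC(=CC2=O)/C(C)=C\1 | intermediate
22 | chloro(methyl)aluminium alkoxide of 23 | C[C@]1(O[Al](C)Cl)C(=O)O[C@H]2[C@H]1/C=C\[C@]3(C)OC(=CC3=O)/C(C)=C\2 | intermediate
23 | α-hydroxy-α-methyl lactone with Z C8=C9 alkene (key-step product; OH cis to C8, H6/H7 trans) | C[C@]1(O)C(=O)O[C@H]2[C@H]1/C=C\[C@]3(C)OC(=CC3=O)/C(C)=C\2 | intermediate
24 | 8β,9β,11β-triol | O[C@H]1[C@@H]2[C@@H](/C=C(/C)C3=CC(=O)[C@@](C)(O3)[C@H]1O)OC(=O)[C@@]2(O)C | intermediate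
25 | tigloyl chloride | C/C=C(\C)C(=O)Cl | starting material
26 | 8-O-tiglate 9,11-diol | C/C=C(\C)C(=O)O[C@H]1[C@@H]2[C@@H](/C=C(/C)C3=CC(=O)[C@@](C)(O3)[C@H]1O)OC(=O)[C@@]2(O)C | intermediate
27 | 8-O-tiglate 9-O-TES 11-ol | C/C=C(\C)C(=O)O[C@H]1[C@@H]2[C@@H](/C=C(/C)C3=CC(=O)[C@@](C)(O3)[C@H]1O[Si](CC)(CC)CC)OC(=O)[C@@]2(O)C | intermediate
28 | α-methylene lactone (8-O-tiglate, 9-O-TES) | C/C=C(\C)C(=O)O[C@H]1[C@@H]2[C@@H](/C=C(/C)C3=CC(=O)[C@@](C)(O3)[C@H]1O[Si](CC)(CC)CC)OC(=O)C2=C | intermediate
29 | 11,13-spiro-epoxy lactone (oxygen α) | C/C=C(\C)C(=O)O[C@H]1[C@@H]2[C@@H](/C=C(/C)C3=CC(=O)[C@@](C)(O3)[C@H]1O[Si](CC)(CC)CC)OC(=O)[C@]24CO4 | intermediate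
30 | 9-O-TES chlorohydrin | C/C=C(\C)C(=O)O[C@H]1[C@@H]2[C@@H](/C=C(/C)C3=CC(=O)[C@@](C)(O3)[C@H]1O[Si](CC)(CC)CC)OC(=O)[C@]2(O)CCl | intermediate
31 | CNP0272644.2 | C/C=C(\C)C(=O)O[C@H]1[C@@H]2[C@@H](/C=C(/C)C3=CC(=O)[C@@](C)(O3)[C@H]1O)OC(=O)[C@]2(O)CCl | target

**Step count**

Total step count: 19. Longest linear sequence: 16 steps (8 to 31, steps 4–19); steps 1–3 form the short branch.

**Steps most likely to fail**

1. **Step 13 (key step).**
   - The 1,2-disubstituted alkene is a weak ene donor and the ester must first reach its s-cis rotamer, so the reaction may simply be too slow.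
   - Competing processes are ionisation of the bis-allylic C6–O6 bond, methyl transfer from aluminium to the ketone, and a stepwise cationic closure ending in chloride capture.
   - The fallback uses known chemistry (an oxidative radical lactone annulation); it sets out from 19 and comes back at 28.
   - Alcohol 19 is esterified (DCC, DMAP) with mono-tert-butyl malonate to the mixed malonate F1.
   - Mn(OAc)3·2H2O and Cu(OAc)2 in AcOH at 60 °C generate the malonyl radical, which closes 5-exo onto C7 from the face of O6. Cu(OAc)2 then oxidises the C8 radical with loss of a C9 hydrogen to give the α-(tert-butoxycarbonyl) lactone with the Z C8=C9 alkene F2.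
   - Upjohn dihydroxylation gives the 8,9-diol F3, tigloyl chloride gives the 8-O-tiglate F4, and CF3CO2H gives the lactone acid F5.
   - Aqueous formaldehyde with Et2NH (decarboxylative Mannich methylenation) gives the 9-hydroxy α-methylene lactone F6, whose silylation with TESOTf gives 28.

2. **Step 10 (ring-closing metathesis).**
   - Strain in the bridged ring may divert the diene into oligomerisation.
   - The vinyl group beside the bulky silyl ether may engage slowly, and ruthenium hydrides may isomerise the alkenes.
   - The fallback reverses the order of the two ring closures; it sets out from 16 and comes back at 18.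
   - The open and more flexible hydroxy ynone 16 is closed first by metathesis to the ten-membered cyclic dienynone F7. A transannular gold-catalysed 5-endo-dig cyclisation of its tertiary hydroxyl onto the ynone then lays the ether bridge and gives 18.

3. **Step 15 (selective tigloylation).**
   - Discrimination between O8 and O9 may be poor, and double acylation or acyl migration across the cis-diol may occur.
   - The fallback replaces steric discrimination by template activation; it sets out from 24 and comes back at 26.
   - Triol 24 is heated with Bu2SnO in toluene (Dean–Stark) to the 8,9-O-dibutylstannylene acetal F8. In this acetal the less hindered oxygen is the activated one, and treatment with tigloyl chloride at 0 °C followed by aqueous work-up gives 26.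

**Further compounds**

F1 | step 13 | tert-butyl malonate mixed ester of 19 | CC(C)(C)OC(=O)CC(=O)O[C@H]1/C=C\C[C@]2(C)OC(=CC2=O)/C(C)=C\1
F2 | step 13 | α-(tert-butoxycarbonyl) trans-fused lactone with Z C8=C9 alkene (ester trans to C8) | CC(C)(C)OC(=O)[C@@H]1C(=O)O[C@H]2[C@H]1/C=C\[C@]3(C)OC(=CC3=O)/C(C)=C\2
F3 | step 13 | 8β,9β-diol of F2 | O[C@H]1[C@@H]2[C@@H](/C=C(/C)C3=CC(=O)[C@@](C)(O3)[C@H]1O)OC(=O)[C@H]2C(=O)OC(C)(C)C
F4 | step 13 | 8-O-tiglate of F3 | C/C=C(\C)C(=O)O[C@H]1[C@@H]2[C@@H](/C=C(/C)C3=CC(=O)[C@@](C)(O3)[C@H]1O)OC(=O)[C@H]2C(=O)OC(C)(C)C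
F5 | step 13 | lactone α-carboxylic acid from F4 | C/C=C(\C)C(=O)O[C@H]1[C@@H]2[C@@H](/C=C(/C)C3=CC(=O)[C@@](C)(O3)[C@H]1O)OC(=O)[C@H]2C(=O)O
F6 | step 13 | 9-hydroxy 8-O-tiglate α-methylene lactone | C/C=C(\C)C(=O)O[C@H]1[C@@H]2[C@@H](/C=C(/C)C3=CC(=O)[C@@](C)(O3)[C@H]1O)OC(=O)C2=C
F7 | step 10 | ten-membered cyclic hydroxy dienynone 6-O-TBS ether (4Z,7Z,6S,10S) | C[C@]1(O)C/C=C\[C@H](O[Si](C)(C)C(C)(C)C)/C=C(/C)C#CC1=O
F8 | step 15 | 8,9-O-dibutylstannylene acetal of 24 | CCCC[Sn]4(CCCC)O[C@H]1[C@@H]2[C@@H](/C=C(/C)C3=CC(=O)[C@@](C)(O3)[C@H]1O4)OC(=O)[C@@]2(O)C
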